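**Retrosynthetic overview** (cyclohexene atoms: C1 = CH–aroyl, C2 = CH–chalcone aryl, C3H=C4(CH3), C5H2, C6 = CH–(2,4-dihydroxyphenyl))
1. The target (28) ⇐ global O-deprotection ⇐ carbonylative Heck attachment of the 4-oxygenated cinnamoyl arm to aryl bromide 24.
2. 24 ⇐ palladium-catalysed ring expansion of 1-arylcyclobutanol 23: the carbinol–CH2 ring bond is cut (the aryl ketone appears on C1) and that CH2 (C5) is joined to the iodine-bearing alkenyl carbon (C4), which closes the cyclohexene at C4–C5.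
3. Enabling feature: the exocyclic aroyl carbon and ring carbon C5 are 1,3-related through C1–C6, so C(=O)–C1–C6–C5 can be stored as a four-membered carbinol ring while C4 with its methyl group waits as a (Z)-alkenyl iodide on the C1–C2–C3 arm.
4. 23 ⇐ aryllithium 20 + cis-2,3-disubstituted cyclobutanone 15, then trans-hydrostannation/iodination; 15 ⇐ 1,4-alkynylation/kinetic protonation of (E)-arylidene cyclobutanone 13 ⇐ asymmetric copper hydride reduction/aldol condensation of cyclobutenone 6 with aldehyde 8.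
5. Ring order: cyclobutene (bought in 3) → stereodefined cyclobutane (steps 4–6) → cyclohexene (step 12); the arenes come from 4-bromoresorcinol (1, twice), 5-bromoresorcinol (16) and 4-acetoxystyrene (25).

Key step: step 12

Assumption: 3-ethoxycyclobut-2-en-1-one (3) is taken as purchasable, and the ligand antipode written in step 4 is the one assumed to give (3S)-9, to be confirmed in the first run and exchanged for its mirror image otherwise.

Step 1
Reactants: 1 4-bromobenzene-1,3-diol
Product: 2 1-bromo-2,4-bis(methoxymethoxy)benzene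
Conditions: MOMCl, i-Pr2NEt, CH2Cl2, 0 °C to rt
Reagents that add atoms: chloromethyl methyl ether, COCCl
Why: Double O-alkylation of the phenols with chloromethyl methyl ether under amine base (MOM ether formation) should be clean, and the MOM groups later direct metalation and withstand every organometallic step.

Step 2
Reactants: 2 1-bromo-2,4-bis(methoxymethoxy)benzene; 3 3-ethoxycyclobut-2-en-1-one
Product: 6 3-[2,4-bis(methoxymethoxy)phenyl]cyclobut-2-en-1-one, via aryllithium 4 (not isolated), via lithium alkoxide 5 (not isolated)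
Conditions: n-BuLi, THF, −78 °C; then 3, −78 °C; then 1 M HCl, 0 °C
Reagents that add atoms: water, O
Why: Bromine–lithium exchange and 1,2-addition of the aryllithium to the vinylogous ester, followed by acid hydrolysis with allylic transposition (Stork–Danheiser transposition), should give the 3-arylcyclobutenone without touching the MOM ethers.

Step 3
Reactants: 2 1-bromo-2,4-bis(methoxymethoxy)benzene
Product: 8 3-bromo-2,6-bis(methoxymethoxy)benzaldehyde, via aryllithium 7 (not isolated)
Conditions: LiN(i-Pr)2, THF, −78 °C; then DMF, −78 °C to 0 °C; aq NH4Cl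
Reagents that add atoms: N,N-dimethylformamide, CN(C)C=O
Why: Directed ortho-metalation with the non-nucleophilic amide base should occur at the position flanked by both OMOM groups and leave the C–Br bond intact, and formylation with DMF should give the aldehyde.

Step 4
Reactants: 6 3-[2,4-bis(methoxymethoxy)phenyl]cyclobut-2-en-1-one; 8 3-bromo-2,6-bis(methoxymethoxy)benzaldehyde
Product: 11 (3S)-3-[2,4-bis(methoxymethoxy)phenyl]-2-{[3-bromo-2,6-bis(methoxymethoxy)phenyl](hydroxy)methyl}cyclobutan-1-one (mixture of epimers at C2 and the carbinol carbon), via silyl enol ether 9 (not isolated), via lithium enolate 10 (not isolated)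
Conditions: CuCl (5 mol %), NaOt-Bu (5 mol %), (S)-DTBM-SEGPHOS (5.5 mol %), PhMe2SiH, toluene, −20 °C; then MeLi, THF, −78 to −20 °C; then 8, −78 °C; aq NH4Cl
Reagents that add atoms: none
Why: Copper hydride-catalysed asymmetric 1,4-reduction puts hydride on one enantiotopic face of the β-aryl enone, which sets C3 under ligand control and gives one regioisomer of silyl enol ether, and its lithium enolate (Si–O cleavage by MeLi) then undergoes a directed aldol addition to the non-enolisable aldehyde, the two extra stereocentres being erased in step 5.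

Step 5
Reactants: 11 the aldol mixture from step 4
Product: 13 (2E,3R)-3-[2,4-bis(methoxymethoxy)phenyl]-2-{[3-bromo-2,6-bis(methoxymethoxy)phenyl]methylidene}cyclobutan-1-one, via mesylate 12 (not isolated)
Conditions: MsCl, Et3N, CH2Cl2, 0 °C; then DBU, 0 °C to rt
Reagents that add atoms: none
Why: Mesylation and E1cB elimination complete the aldol condensation and should give the (E)-alkylidene ketone with the aryl group anti to the carbonyl group, C3 staying untouched (its descriptor becomes R only through a change of CIP priorities).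

Step 6
Reactants: 13 the (2E,3R)-arylidene cyclobutanone
Product: 15 (2R,3S)-3-[2,4-bis(methoxymethoxy)phenyl]-2-{(1R)-1-[3-bromo-2,6-bis(methoxymethoxy)phenyl]but-2-yn-1-yl}cyclobutan-1-one (2,3-cis), via boron enolate 14 (not isolated)
Conditions: B-(prop-1-ynyl)-9-BBN (from MeC≡CLi, B-methoxy-9-BBN, BF3·OEt2, THF, −78 °C to rt), pentane/THF, 0 °C to rt; then MeOH, −78 to 0 °C; pH 7 buffer; used at once
Reagents that add atoms: B-(prop-1-ynyl)-9-borabicyclo[3.3.1]nonane, CC#CB1C2CCCC1CCC2 (made in the flask from prop-1-ynyllithium, [Li]C#CC)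
Why: 1,4-Addition of the B-alkynyl-9-BBN to the s-cis enone through a six-membered cyclic transition state should deliver the alkynyl group to the exocyclic carbon on the face opposite the C3 aryl group (this sets the side-chain stereocentre), and kinetic protonation of the boron enolate at C2, again anti to that aryl group and to the side-chain aryl group held on the same face by A(1,3) strain, should give the cis-2,3 ketone, which the strained ring enolises reluctantly.

Step 7
Reactants: 16 5-bromobenzene-1,3-diol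
Product: 17 1-bromo-3,5-bis(methoxymethoxy)benzene
Conditions: MOMCl, i-Pr2NEt, CH2Cl2, 0 °C to rt
Reagents that add atoms: chloromethyl methyl ether, COCCl
Why: MOM ether formation as in step 1.

Step 8
Reactants: 17 1-bromo-3,5-bis(methoxymethoxy)benzene
Product: 19 5-bromo-1,3-bis(methoxymethoxy)-2-(3-methylbut-2-en-1-yl)benzene, via aryllithium 18 (not isolated)
Conditions: LiN(i-Pr)2, THF, −78 °C; then prenyl bromide, −78 to 0 °C
Reagents that add atoms: 1-bromo-3-methylbut-2-ene, CC(C)=CCBr
Why: Directed ortho-lithiation at the carbon between the two OMOM groups (the amide base does not exchange bromine) followed by SN2 allylation with prenyl bromide should place the prenyl group between the oxygens.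

Step 9
Reactants: 19 5-bromo-1,3-bis(methoxymethoxy)-2-(3-methylbut-2-en-1-yl)benzene; 15 the cis-2,3-disubstituted cyclobutanone
Product: 21 (1R,2R,3S)-3-[2,4-bis(methoxymethoxy)phenyl]-1-[3,5-bis(methoxymethoxy)-4-(3-methylbut-2-en-1-yl)phenyl]-2-{(1R)-1-[3-bromo-2,6-bis(methoxymethoxy)phenyl]but-2-yn-1-yl}cyclobutan-1-ol, via aryllithium 20 (not isolated)
Conditions: n-BuLi (0.98 equiv), THF, −78 °C; then 15, −78 °C; aq NH4Cl
Reagents that add atoms: none
Why: Bromine–lithium exchange and 1,2-addition of the aryllithium to the strained, highly electrophilic ketone should outrun enolisation at −78 °C and occur anti to the C2 side chain and the C3 aryl group, and the new carbinol stereocentre, lost again in step 12, only has to place the OH cis to the side chain.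

Step 10
Reactants: 21 the alkynyl cyclobutanol
Product: 22 (1R,2R,3S)-3-[2,4-bis(methoxymethoxy)phenyl]-1-[3,5-bis(methoxymethoxy)-4-(3-methylbut-2-en-1-yl)phenyl]-2-{(1R,2Z)-1-[3-bromo-2,6-bis(methoxymethoxy)phenyl]-3-(tributylstannyl)but-2-en-1-yl}cyclobutan-1-ol
Conditions: Bu3SnH, [Cp*Ru(MeCN)3]PF6 (5 mol %), CH2Cl2, rt
Reagents that add atoms: tributyltin hydride, CCCC[SnH](CCCC)CCCC
Why: Ruthenium-catalysed trans-hydrostannation should add H and Sn anti across the internal alkyne with tin on the methyl-bearing carbon, distal to the congested branched propargylic carbon (the cationic, chloride-free catalyst is chosen so that the remote hydroxyl group does not steer tin to the proximal carbon), giving the (Z)-alkenylstannane with tin cis to the branched carbon.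

Step 11
Reactants: 22 the (Z)-alkenylstannane
Product: 23 (1R,2R,3S)-3-[2,4-bis(methoxymethoxy)phenyl]-1-[3,5-bis(methoxymethoxy)-4-(3-methylbut-2-en-1-yl)phenyl]-2-{(1R,2Z)-1-[3-bromo-2,6-bis(methoxymethoxy)phenyl]-3-iodobut-2-en-1-yl}cyclobutan-1-ol
Conditions: I2, CH2Cl2, 0 °C
Reagents that add atoms: iodine, II
Why: Iododestannylation with retention of alkene geometry should give the (Z)-alkenyl iodide, the prenyl alkene and the arenes not being attacked by iodine at 0 °C.

Step 12
Reactants: 23 the (Z)-iodoalkenyl cyclobutanol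
Product: 24 [3,5-bis(methoxymethoxy)-4-(3-methylbut-2-en-1-yl)phenyl]{(1R,2S,6S)-6-[2,4-bis(methoxymethoxy)phenyl]-2-[3-bromo-2,6-bis(methoxymethoxy)phenyl]-4-methylcyclohex-3-en-1-yl}methanone
Conditions: Pd(OAc)2 (10 mol %), PPh3 (20 mol %), Cs2CO3, toluene (degassed), 70 °C
Reagents that add atoms: none
Why: Proposed new method: zerovalent palladium should insert into the alkenyl C–I bond, the caesium cyclobutanolate should displace iodide to give a seven-membered alkenylpalladium alkoxide chelate, β-carbon elimination should then break the strained carbinol–CH2 ring bond (unveiling the aryl ketone and a primary alkylpalladium), and C(sp3)–C(sp2) reductive elimination from the resulting seven-membered palladacycle should join the CH2 group to the methyl-bearing alkenyl carbon. The closest known reaction type is the intermolecular palladium-catalysed ring-opening arylation and alkenylation of tert-cyclobutanols with aryl or alkenyl halides (β-carbon elimination, then reductive elimination), of which this is the so far undescribed tethered, ring-expanding variant. The cyclohexene is closed by that reductive elimination, a net 1,3-shift of the CH2 carbon from the carbinol carbon to the alkenyl carbon that turns the four-membered ring into the six-membered one and is driven by release of roughly 26 kcal/mol of ring strain; the (Z)-geometry of the iodide (iodine cis to the branched carbon) is what lets the double bond end up inside the ring. No stereocentre is created: C2, C3 and the side-chain carbon of 23 take part in no bond change and become C1, C6 and C2 of 24, and the carbinol centre is destroyed. The step needs cleavage of the carbinol–CH2 bond and not of the carbinol–CH bond (secured because it gives the primary alkylpalladium and is the only one of the two bonds lying outside the chelate ring, the alternative leading to a strained five-membered palladacycle), reductive elimination faster than β-hydride elimination or C–O bond formation (cis alkyl/alkenyl pair held in the palladacycle, hindered tertiary alkoxide), insertion into C–I before the hindered electron-rich aryl C–Br bond (iodide, 70 °C) and no epimerisation of the new α-keto stereocentre (insoluble carbonate in toluene, reaction stopped at full conversion).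

Step 13
Reactants: 24 the cyclohexenyl aryl ketone (aryl bromide); 25 4-ethenylphenyl acetate (4-acetoxystyrene)
Product: 26 4-[(1E)-3-{3-[(1S,5S,6R)-6-{[3,5-bis(methoxymethoxy)-4-(3-methylbut-2-en-1-yl)phenyl]carbonyl}-5-[2,4-bis(methoxymethoxy)phenyl]-3-methylcyclohex-2-en-1-yl]-2,4-bis(methoxymethoxy)phenyl}-3-oxoprop-1-en-1-yl]phenyl acetate
Conditions: CO (5 bar), [Pd(cinnamyl)Cl]2 (2.5 mol %), di(1-adamantyl)-n-butylphosphine (10 mol %), Et3N, 1,4-dioxane, 100 °C
Reagents that add atoms: carbon monoxide, [C-]#[O+]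
Why: Carbonylative Heck reaction: CO insertion into the arylpalladium bromide, addition of the aroylpalladium to the styrene and β-hydride elimination should give the (E)-chalcone directly under weakly basic conditions that spare the α-stereocentre.

Step 14
Reactants: 26 the hexakis-MOM chalcone acetate
Product: 28 target, via hexakis(trimethylsilyl) ether 27 (not isolated)
Conditions: TMSOTf, 2,2′-bipyridyl, MeCN, 0 °C to rt; then K2CO3 (cat.), MeOH, 0 °C; pH 5 buffer
Reagents that add atoms: none
Why: Silyl triflate/2,2′-bipyridyl exchange converts aryl MOM ethers into aryl silyl ethers without protic acid, and mild carbonate methanolysis then frees all seven phenols, which should avoid acid-induced ketalisation of the ketone by the flanking phenols and cyclisation of the prenyl group.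

**Compound list**
1 | 4-bromobenzene-1,3-diol | Oc1ccc(Br)c(O)c1 | starting material
2 | 1-bromo-2,4-bis(methoxymethoxy)benzene | COCOc1ccc(Br)c(OCOC)c1 | intermediate
3 | 3-ethoxycyclobut-2-en-1-one | CCOC1=CC(=O)C1 | starting material
4 | [2,4-bis(methoxymethoxy)phenyl]lithium | [Li]c1ccc(OCOC)cc1OCOC | intermediate
5 | lithium 1-[2,4-bis(methoxymethoxy)phenyl]-3-ethoxycyclobut-2-en-1-olate | [Li]OC1(C=C(OCC)C1)c1ccc(OCOC)cc1OCOC | intermediate
6 | 3-[2,4-bis(methoxymethoxy)phenyl]cyclobut-2-en-1-one | O=C1C=C(c2ccc(OCOC)cc2OCOC)C1 | intermediate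
7 | [3-bromo-2,6-bis(methoxymethoxy)phenyl]lithium | [Li]c1c(OCOC)ccc(Br)c1OCOC | intermediate
8 | 3-bromo-2,6-bis(methoxymethoxy)benzaldehyde | O=Cc1c(OCOC)ccc(Br)c1OCOC | intermediate
9 | {[(3S)-3-[2,4-bis(methoxymethoxy)phenyl]cyclobut-1-en-1-yl]oxy}dimethyl(phenyl)silane | C[Si](C)(c1ccccc1)OC1=C[C@@H](c2ccc(OCOC)cc2OCOC)C1 | intermediate
10 | lithium (3S)-3-[2,4-bis(methoxymethoxy)phenyl]cyclobut-1-en-1-olate | [Li]OC1=C[C@@H](c2ccc(OCOC)cc2OCOC)C1 | intermediate
11 | (3S)-3-[2,4-bis(methoxymethoxy)phenyl]-2-{[3-bromo-2,6-bis(methoxymethoxy)phenyl](hydroxy)methyl}cyclobutan-1-one, mixture of epimers at C2 and the carbinol carbon | O=C1C[C@H](c2ccc(OCOC)cc2OCOC)C1C(O)c1c(OCOC)ccc(Br)c1OCOC | intermediate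
12 | methanesulfonate of 11 (same epimer mixture) | O=C1C[C@H](c2ccc(OCOC)cc2OCOC)C1C(OS(C)(=O)=O)c1c(OCOC)ccc(Br)c1OCOC | intermediate
13 | (2E,3R)-3-[2,4-bis(methoxymethoxy)phenyl]-2-{[3-bromo-2,6-bis(methoxymethoxy)phenyl]methylidene}cyclobutan-1-one | O=C1C[C@H](c2ccc(OCOC)cc2OCOC)/C1=C\c1c(OCOC)ccc(Br)c1OCOC | intermediate
14 | boron enolate of 15 (O-bound 9-borabicyclo[3.3.1]nonan-9-yl, ring C1=C2 double bond, C3 and side-chain stereocentres as in 15) | C1(OB2C3CCCC2CCC3)=C([C@@H](c2c(OCOC)ccc(Br)c2OCOC)C#CC)[C@@H](c2ccc(OCOC)cc2OCOC)C1 | intermediate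
15 | (2R,3S)-3-[2,4-bis(methoxymethoxy)phenyl]-2-{(1R)-1-[3-bromo-2,6-bis(methoxymethoxy)phenyl]but-2-yn-1-yl}cyclobutan-1-one (2,3-cis) | O=C1C[C@H](c2ccc(OCOC)cc2OCOC)[C@@H]1[C@@H](c1c(OCOC)ccc(Br)c1OCOC)C#CC | intermediate
16 | 5-bromobenzene-1,3-diol | Oc1cc(O)cc(Br)c1 | starting material
17 | 1-bromo-3,5-bis(methoxymethoxy)benzene | COCOc1cc(Br)cc(OCOC)c1 | intermediate
18 | [4-bromo-2,6-bis(methoxymethoxy)phenyl]lithium | [Li]c1c(OCOC)cc(Br)cc1OCOC | intermediate
19 | 5-bromo-1,3-bis(methoxymethoxy)-2-(3-methylbut-2-en-1-yl)benzene | COCOc1cc(Br)cc(OCOC)c1CC=C(C)C | intermediate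
20 | [3,5-bis(methoxymethoxy)-4-(3-methylbut-2-en-1-yl)phenyl]lithium | [Li]c1cc(OCOC)c(CC=C(C)C)c(OCOC)c1 | intermediate
21 | (1R,2R,3S)-3-[2,4-bis(methoxymethoxy)phenyl]-1-[3,5-bis(methoxymethoxy)-4-(3-methylbut-2-en-1-yl)phenyl]-2-{(1R)-1-[3-bromo-2,6-bis(methoxymethoxy)phenyl]but-2-yn-1-yl}cyclobutan-1-ol | O[C@]1(c2cc(OCOC)c(CC=C(C)C)c(OCOC)c2)C[C@H](c2ccc(OCOC)cc2OCOC)[C@@H]1[C@@H](c1c(OCOC)ccc(Br)c1OCOC)C#CC | intermediate
22 | (1R,2R,3S)-3-[2,4-bis(methoxymethoxy)phenyl]-1-[3,5-bis(methoxymethoxy)-4-(3-methylbut-2-en-1-yl)phenyl]-2-{(1R,2Z)-1-[3-bromo-2,6-bis(methoxymethoxy)phenyl]-3-(tributylstannyl)but-2-en-1-yl}cyclobutan-1-ol | O[C@]1(c2cc(OCOC)c(CC=C(C)C)c(OCOC)c2)C[C@H](c2ccc(OCOC)cc2OCOC)[C@@H]1[C@@H](c1c(OCOC)ccc(Br)c1OCOC)/C=C(\[Sn](CCCC)(CCCC)CCCC)C | intermediate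
23 | (1R,2R,3S)-3-[2,4-bis(methoxymethoxy)phenyl]-1-[3,5-bis(methoxymethoxy)-4-(3-methylbut-2-en-1-yl)phenyl]-2-{(1R,2Z)-1-[3-bromo-2,6-bis(methoxymethoxy)phenyl]-3-iodobut-2-en-1-yl}cyclobutan-1-ol | O[C@]1(c2cc(OCOC)c(CC=C(C)C)c(OCOC)c2)C[C@H](c2ccc(OCOC)cc2OCOC)[C@@H]1[C@@H](c1c(OCOC)ccc(Br)c1OCOC)/C=C(\I)C | intermediate
24 | [3,5-bis(methoxymethoxy)-4-(3-methylbut-2-en-1-yl)phenyl]{(1R,2S,6S)-6-[2,4-bis(methoxymethoxy)phenyl]-2-[3-bromo-2,6-bis(methoxymethoxy)phenyl]-4-methylcyclohex-3-en-1-yl}methanone | CC(C)=CCc1c(OCOC)cc(C(=O)[C@H]2[C@@H](c3c(OCOC)ccc(Br)c3OCOC)C=C(C)C[C@@H]2c2ccc(OCOC)cc2OCOC)cc1OCOC | intermediate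
25 | 4-ethenylphenyl acetate | CC(=O)Oc1ccc(C=C)cc1 | starting material
26 | 4-[(1E)-3-{3-[(1S,5S,6R)-6-{[3,5-bis(methoxymethoxy)-4-(3-methylbut-2-en-1-yl)phenyl]carbonyl}-5-[2,4-bis(methoxymethoxy)phenyl]-3-methylcyclohex-2-en-1-yl]-2,4-bis(methoxymethoxy)phenyl}-3-oxoprop-1-en-1-yl]phenyl acetate | CC(C)=CCc1c(OCOC)cc(C(=O)[C@H]2[C@@H](c3c(OCOC)ccc(C(=O)/C=C/c4ccc(OC(C)=O)cc4)c3OCOC)C=C(C)C[C@@H]2c2ccc(OCOC)cc2OCOC)cc1OCOC | intermediate
27 | hexakis(trimethylsilyl) ether corresponding to 26 (all six MOM groups replaced by SiMe3, acetate retained) | CC(C)=CCc1c(O[Si](C)(C)C)cc(C(=O)[C@H]2[C@@H](c3c(O[Si](C)(C)C)ccc(C(=O)/C=C/c4ccc(OC(C)=O)cc4)c3O[Si](C)(C)C)C=C(C)C[C@@H]2c2ccc(O[Si](C)(C)C)cc2O[Si](C)(C)C)cc1O[Si](C)(C)C | intermediate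
28 | (2E)-1-{3-[(1S,5S,6R)-6-[3,5-dihydroxy-4-(3-methylbut-2-en-1-yl)benzoyl]-5-(2,4-dihydroxyphenyl)-3-methylcyclohex-2-en-1-yl]-2,4-dihydroxyphenyl}-3-(4-hydroxyphenyl)prop-2-en-1-one | CC(C)=CCc1c(O)cc(C(=O)[C@H]2[C@@H](c3c(O)ccc(C(=O)/C=C/c4ccc(O)cc4)c3O)C=C(C)C[C@@H]2c2ccc(O)cc2O)cc1O | target

**Totals**
Total step count: 14. Longest linear sequence: 11 steps (1, 2, 4, 5, 6, 9, 10, 11, 12, 13, 14).

**Steps most likely to fail**

Step 12 (proposed new method). What may go wrong: the tethered alkenylpalladium alkoxide may not reach the syn-coplanar geometry needed for β-carbon elimination, or the alkylpalladium may undergo β-hydride elimination or protonation faster than ring-closing reductive elimination. Fallback (known chemistry only), setting out from 13 and returning at 24: copper-catalysed 1,4-addition of CH2=CHMgBr (CuBr·SMe2, THF, −78 °C) with cold kinetic protonation should give the cis vinyl ketone F1; aryllithium 20 should add as in step 9 to give the cyclobutanol F2; the established intermolecular palladium-catalysed ring-opening alkenylation of a tert-cyclobutanol, here with 2-bromopropene (Pd(OAc)2, PPh3, Cs2CO3, toluene, 80 °C), should cut the same carbinol–CH2 bond and make the same CH2–C(CH3)= bond in the open-chain diene ketone F3; ring-closing metathesis (second-generation Grubbs catalyst, CH2Cl2, 40 °C) then closes the cyclohexene at its double bond and gives 24.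

Step 6. What may go wrong: addition of the alkynylborane on the aryl-shielded face, or loss of the cis relationship through protonation from the wrong face or enolisation during work-up. Fallback, setting out from 13 and returning at 24: the boron enolate is deliberately quenched under equilibrating conditions (MeOH, then Et3N, 25 °C) to the more stable trans ketone F4, which is carried through the conditions of steps 9 to 12 as the cyclobutanol F5, the alkenylstannane F6, the alkenyl iodide F7 and the C1-epimeric cyclohexenyl ketone F8; base-mediated equilibration of the α-carbon of F8 (DBU, toluene, 60 °C) should then favour 24, in which the aroyl and C6-aryl groups can both be equatorial, and unconverted F8 is recycled.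

Step 4. What may go wrong: poor enantioface discrimination by the copper hydride catalyst on the small, planar four-membered enone, or competing 1,2-reduction. Fallback, setting out from 6 and returning at 10: hydrogenation (H2, Pd/C, EtOAc) gives the achiral 3-arylcyclobutanone F9, and enantioselective deprotonation with a chiral lithium amide (C2-symmetric LiN[CH(CH3)Ph]2 of the hand that leads to the 3S configuration, LiCl, THF, −100 °C; desymmetrisation of the two enantiotopic α-methylene groups) gives the lithium enolate 10, which is treated with 8 as in step 4.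

**Further compounds**
F1 | step 12 | (2R,3S)-3-[2,4-bis(methoxymethoxy)phenyl]-2-{(1S)-1-[3-bromo-2,6-bis(methoxymethoxy)phenyl]prop-2-en-1-yl}cyclobutan-1-one | O=C1C[C@H](c2ccc(OCOC)cc2OCOC)[C@@H]1[C@@H](c1c(OCOC)ccc(Br)c1OCOC)C=C
F2 | step 12 | (1R,2R,3S)-3-[2,4-bis(methoxymethoxy)phenyl]-1-[3,5-bis(methoxymethoxy)-4-(3-methylbut-2-en-1-yl)phenyl]-2-{(1S)-1-[3-bromo-2,6-bis(methoxymethoxy)phenyl]prop-2-en-1-yl}cyclobutan-1-ol | O[C@]1(c2cc(OCOC)c(CC=C(C)C)c(OCOC)c2)C[C@H](c2ccc(OCOC)cc2OCOC)[C@@H]1[C@@H](c1c(OCOC)ccc(Br)c1OCOC)C=C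
F3 | step 12 | (2R,3S)-3-[2,4-bis(methoxymethoxy)phenyl]-1-[3,5-bis(methoxymethoxy)-4-(3-methylbut-2-en-1-yl)phenyl]-2-{(1S)-1-[3-bromo-2,6-bis(methoxymethoxy)phenyl]prop-2-en-1-yl}-5-methylhex-5-en-1-one | CC(C)=CCc1c(OCOC)cc(C(=O)[C@@H]([C@@H](c2c(OCOC)ccc(Br)c2OCOC)C=C)[C@@H](c2ccc(OCOC)cc2OCOC)CC(C)=C)cc1OCOC
F4 | step 6 | (2S,3S)-3-[2,4-bis(methoxymethoxy)phenyl]-2-{(1R)-1-[3-bromo-2,6-bis(methoxymethoxy)phenyl]but-2-yn-1-yl}cyclobutan-1-one (2,3-trans) | O=C1C[C@H](c2ccc(OCOC)cc2OCOC)[C@H]1[C@@H](c1c(OCOC)ccc(Br)c1OCOC)C#CC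
F5 | step 6 | (1S,2S,3S)-3-[2,4-bis(methoxymethoxy)phenyl]-1-[3,5-bis(methoxymethoxy)-4-(3-methylbut-2-en-1-yl)phenyl]-2-{(1R)-1-[3-bromo-2,6-bis(methoxymethoxy)phenyl]but-2-yn-1-yl}cyclobutan-1-ol | O[C@@]1(c2cc(OCOC)c(CC=C(C)C)c(OCOC)c2)C[C@H](c2ccc(OCOC)cc2OCOC)[C@H]1[C@@H](c1c(OCOC)ccc(Br)c1OCOC)C#CC
F6 | step 6 | (1S,2S,3S)-3-[2,4-bis(methoxymethoxy)phenyl]-1-[3,5-bis(methoxymethoxy)-4-(3-methylbut-2-en-1-yl)phenyl]-2-{(1R,2Z)-1-[3-bromo-2,6-bis(methoxymethoxy)phenyl]-3-(tributylstannyl)but-2-en-1-yl}cyclobutan-1-ol | O[C@@]1(c2cc(OCOC)c(CC=C(C)C)c(OCOC)c2)C[C@H](c2ccc(OCOC)cc2OCOC)[C@H]1[C@@H](c1c(OCOC)ccc(Br)c1OCOC)/C=C(\[Sn](CCCC)(CCCC)CCCC)C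
F7 | step 6 | (1S,2S,3S)-3-[2,4-bis(methoxymethoxy)phenyl]-1-[3,5-bis(methoxymethoxy)-4-(3-methylbut-2-en-1-yl)phenyl]-2-{(1R,2Z)-1-[3-bromo-2,6-bis(methoxymethoxy)phenyl]-3-iodobut-2-en-1-yl}cyclobutan-1-ol | O[C@@]1(c2cc(OCOC)c(CC=C(C)C)c(OCOC)c2)C[C@H](c2ccc(OCOC)cc2OCOC)[C@H]1[C@@H](c1c(OCOC)ccc(Br)c1OCOC)/C=C(\I)C
F8 | step 6 | [3,5-bis(methoxymethoxy)-4-(3-methylbut-2-en-1-yl)phenyl]{(1S,2S,6S)-6-[2,4-bis(methoxymethoxy)phenyl]-2-[3-bromo-2,6-bis(methoxymethoxy)phenyl]-4-methylcyclohex-3-en-1-yl}methanone (C1 epimer of 24) | CC(C)=CCc1c(OCOC)cc(C(=O)[C@@H]2[C@@H](c3c(OCOC)ccc(Br)c3OCOC)C=C(C)C[C@@H]2c2ccc(OCOC)cc2OCOC)cc1OCOC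
F9 | step 4 | 3-[2,4-bis(methoxymethoxy)phenyl]cyclobutan-1-one | O=C1CC(c2ccc(OCOC)cc2OCOC)C1
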